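**Retrosynthetic overview**
- Oxirane last: both epoxide C–O bonds come from a catalyst-controlled Shi epoxidation of the E-trisubstituted olefin of the complete alkene lactone.
- γ-Lactone second: chromium-catalysed asymmetric 2-(ethoxycarbonyl)allylation of a β,γ-unsaturated aldehyde sets C5, and acid closes the lactone (acyl C–O).
- Key disconnection, C5–O: the aldehyde comes from anti-Markovnikov hydration of the terminal alkyne of an (E)-enyne aryl ether; the water oxygen becomes the lactone ring oxygen.
- Aryl ether C–O: Mitsunobu union of 7-hydroxy-8-methoxycoumarin with commercial (E)-3-methylpent-2-en-4-yn-1-ol, which already carries the E-olefin.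
- Coumarin ring first: Pechmann-type annulation of 2-methoxyresorcinol with ethyl propiolate. Ring order: pyranone, γ-lactone, oxirane.

Assumption: the (S,S)-ligand in step 4 is taken to give Si-face allylation (5R lactone); if the first run shows the opposite sense, its enantiomer is used.

Step 1
Reactants: 1 2-methoxybenzene-1,3-diol; 2 ethyl prop-2-ynoate
Product: 4 7-hydroxy-8-methoxy-2H-chromen-2-one, via Z-cinnamate ester 3 (not isolated)
Conditions: ZnCl2 (1.0 equiv), 1,4-dioxane, 90 °C
Reagents that add atoms: none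
Why: Pechmann-type coumarin synthesis: ZnCl2-promoted hydroarylation of the propiolate at C4 of the symmetric diol (C4 and C6 are equivalent, so only one coumarin can form), then lactonisation of the Z-cinnamate with loss of ethanol.

Step 2
Reactants: 4 7-hydroxy-8-methoxy-2H-chromen-2-one; 5 (2E)-3-methylpent-2-en-4-yn-1-ol
Product: 6 8-methoxy-7-{[(2E)-3-methylpent-2-en-4-yn-1-yl]oxy}-2H-chromen-2-one
Conditions: PPh3, DIAD, THF, 0 °C to rt
Reagents that add atoms: none
Why: Mitsunobu etherification: the only OH of 4 (pKa about 8) displaces the activated primary allylic oxygen of 5 in an SN2 step that leaves the E-olefin geometry untouched.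

Step 3
Reactants: 6 8-methoxy-7-{[(2E)-3-methylpent-2-en-4-yn-1-yl]oxy}-2H-chromen-2-one
Product: 7 (3E)-5-[(8-methoxy-2-oxo-2H-chromen-7-yl)oxy]-3-methylpent-3-enal
Conditions: [CpRu(MeCN)3]PF6 (4 mol %), 5,5'-bis(trifluoromethyl)-2,2'-bipyridine (4 mol %), NMP–H2O 4:1, 25 °C
Reagents that add atoms: water (SMILES: O)
Why: Proposed new method: the cationic CpRu–bipyridine catalyst turns the terminal alkyne into a ruthenium vinylidene, water adds to its electrophilic terminal carbon and the acyl hydride releases the aldehyde, so the C5–O bond (the future lactone ring oxygen) forms with anti-Markovnikov regiochemistry at neutral pH and 25 °C, where the E-olefin, the allyl aryl ether and the base-labile β,γ-unsaturated aldehyde (prone to conjugation and vinylogous loss of aryloxide) should survive; the closest known reaction is ruthenium-catalysed anti-Markovnikov hydration of simple terminal alkynes, not yet shown on a 1,3-enyne that carries an allylic aryloxy leaving group.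

Step 4
Reactants: 7 (3E)-5-[(8-methoxy-2-oxo-2H-chromen-7-yl)oxy]-3-methylpent-3-enal; 8 ethyl 2-(bromomethyl)prop-2-enoate
Product: 11 (5R)-5-[(2E)-4-[(8-methoxy-2-oxo-2H-chromen-7-yl)oxy]-2-methylbut-2-en-1-yl]-3-methylideneoxolan-2-one, via silyl ether 9 (not isolated), via hydroxy ester 10 (not isolated)
Conditions: CrCl2 (10 mol %), (S,S)-1,8-bis(4-isopropyl-4,5-dihydrooxazol-2-yl)-3,6-diphenyl-9H-carbazole (12 mol %), iPr2NEt (20 mol %), Mn powder, Me3SiCl, THF, rt; then 1 M HCl, THF, 0 °C; CSA (5 mol %), CH2Cl2, rt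
Reagents that add atoms: none
Why: Catalytic asymmetric Nozaki–Hiyama–Kishi 2-(alkoxycarbonyl)allylation: the allylchromium species adds through a closed six-membered transition state to the Si face of the aldehyde under non-basic conditions (ligand control sets C5), and the desilylated γ-hydroxy ester lactonises under mild acid.

Step 5
Reactants: 11 (5R)-5-[(2E)-4-[(8-methoxy-2-oxo-2H-chromen-7-yl)oxy]-2-methylbut-2-en-1-yl]-3-methylideneoxolan-2-one
Product: 12 (5S)-5-{[(2R,3R)-3-{[(8-methoxy-2-oxo-2H-chromen-7-yl)oxy]methyl}-2-methyloxiran-2-yl]methyl}-3-methylideneoxolan-2-one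
Conditions: 1,2:4,5-di-O-isopropylidene-β-D-erythro-2,3-hexodiulo-2,6-pyranose (1.0 equiv), 2KHSO5·KHSO4·K2SO4, NaHCO3, MeCN–H2O (pH 7.5–8), 0 °C
Reagents that add atoms: potassium peroxymonosulfate KHSO5 (SMILES: [K+].[O-]S(=O)(=O)OO)
Why: Shi asymmetric epoxidation: the dioxirane formed in situ from the D-fructose-derived ketone transfers oxygen through a spiro transition state to one face of the electron-rich E-trisubstituted olefin, setting both oxirane centres as 2R,3R under catalyst control, while the electron-poor exo-methylene and coumarin C3–C4 olefins are inert to the electrophilic oxidant; C5 is untouched (its descriptor changes from R to S only because the CIP ranking of its two CH2 arms inverts).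

**Compound list**
1 | 2-methoxybenzene-1,3-diol | COc1c(O)cccc1O | starting material
2 | ethyl prop-2-ynoate | CCOC(=O)C#C | starting material
3 | ethyl (2Z)-3-(2,4-dihydroxy-3-methoxyphenyl)prop-2-enoate | CCOC(=O)/C=C\c1ccc(O)c(OC)c1O | intermediate
4 | 7-hydroxy-8-methoxy-2H-chromen-2-one | COc1c(O)ccc2ccc(=O)oc12 | intermediate
5 | (2E)-3-methylpent-2-en-4-yn-1-ol | C#C/C(C)=C/CO | starting material
6 | 8-methoxy-7-{[(2E)-3-methylpent-2-en-4-yn-1-yl]oxy}-2H-chromen-2-one | C#C/C(C)=C/COc1ccc2ccc(=O)oc2c1OC | intermediate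
7 | (3E)-5-[(8-methoxy-2-oxo-2H-chromen-7-yl)oxy]-3-methylpent-3-enal | O=CC/C(C)=C/COc1ccc2ccc(=O)oc2c1OC | intermediate
8 | ethyl 2-(bromomethyl)prop-2-enoate | C=C(CBr)C(=O)OCC | starting material
9 | ethyl (4R,6E)-8-[(8-methoxy-2-oxo-2H-chromen-7-yl)oxy]-6-methyl-2-methylidene-4-[(trimethylsilyl)oxy]oct-6-enoate | C=C(C[C@@H](C/C(C)=C/COc1ccc2ccc(=O)oc2c1OC)O[Si](C)(C)C)C(=O)OCC | intermediate
10 | ethyl (4R,6E)-4-hydroxy-8-[(8-methoxy-2-oxo-2H-chromen-7-yl)oxy]-6-methyl-2-methylideneoct-6-enoate | C=C(C[C@@H](C/C(C)=C/COc1ccc2ccc(=O)oc2c1OC)O)C(=O)OCC | intermediate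
11 | (5R)-5-[(2E)-4-[(8-methoxy-2-oxo-2H-chromen-7-yl)oxy]-2-methylbut-2-en-1-yl]-3-methylideneoxolan-2-one | C=C1C[C@@H](C/C(C)=C/COc2ccc3ccc(=O)oc3c2OC)OC1=O | intermediate
12 | (5S)-5-{[(2R,3R)-3-{[(8-methoxy-2-oxo-2H-chromen-7-yl)oxy]methyl}-2-methyloxiran-2-yl]methyl}-3-methylideneoxolan-2-one | C=C1C[C@@H](C[C@@]2(C)O[C@@H]2COc2ccc3ccc(=O)oc3c2OC)OC1=O | target

**Step count**
Total steps: 5. Longest linear sequence: 5 (1 → 4 → 6 → 7 → 11 → 12).

**Steps most likely to fail, with fallbacks**

1. Hydration of 6 (step 3, the proposed new method). The catalyst may ionise the allyl aryl ether, or the vinylidene of the conjugated enyne may react sluggishly. The fallback sets out from 6 and uses known chemistry: Brown–Zweifel hydroboration of the terminal alkyne with dicyclohexylborane (THF, 0 °C) gives the dicyclohexyl(dienyl)borane F1. Oxidation of this with pH 7-buffered H2O2 returns to the route at aldehyde 7.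

2. Allylation of 7 (step 4). The aldehyde can conjugate or lose the aryloxide, and the ee on this substrate is untested. The fallback sets out from 7: reduction (NaBH4, MeOH, −20 °C) gives the homoallylic alcohol F2. This is then used in the Krische-type iridium-catalysed transfer-hydrogenative 2-(alkoxycarbonyl)allylation from the alcohol oxidation level: [Ir(cod)Cl]2, (S)-SEGPHOS, 4-chloro-3-nitrobenzoic acid, Cs2CO3 (20 mol %), ethyl 2-{[(tert-butoxycarbonyl)oxy]methyl}prop-2-enoate, THF, 60 °C. The aldehyde is then only a transient species, hydroxy ester 10 forms and lactonises, and the route is rejoined at 11.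

3. Epoxidation of 11 (step 5). The two lactones may not tolerate the aqueous oxidant, or the diastereomer ratio may be low. The fallback sets out from hydroxy ester 10, isolated by leaving out the CSA treatment in step 4. Its free C5 hydroxyl directs a vanadium/bishydroxamic acid-catalysed homoallylic-alcohol epoxidation (VO(OiPr)3, chiral bishydroxamic acid ligand matched to the 4R carbinol, cumene hydroperoxide, toluene, 0 °C) to the epoxy hydroxy ester F3. Lactonisation of this with CSA (cat.) comes back to the route at 12.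

Further compounds
F1 | step 3 | dicyclohexyl{(1E,3E)-5-[(8-methoxy-2-oxo-2H-chromen-7-yl)oxy]-3-methylpenta-1,3-dien-1-yl}borane | B(/C=C/C(C)=C/COc1ccc2ccc(=O)oc2c1OC)(C1CCCCC1)C1CCCCC1
F2 | step 4 | (3E)-5-[(8-methoxy-2-oxo-2H-chromen-7-yl)oxy]-3-methylpent-3-en-1-ol | OCC/C(C)=C/COc1ccc2ccc(=O)oc2c1OC
F3 | step 5 | ethyl (4S)-4-hydroxy-5-[(2R,3R)-3-{[(8-methoxy-2-oxo-2H-chromen-7-yl)oxy]methyl}-2-methyloxiran-2-yl]-2-methylidenepentanoate | C=C(C[C@@H](C[C@@]1(C)O[C@@H]1COc1ccc2ccc(=O)oc2c1OC)O)C(=O)OCC
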